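Ring B is cut across C5'–C6' and C1'–C2'. C1' (with its CO2CH3) and C6' (with its CH3) come from methyl but-2-ynoate, and C2'–C5' come from a 1,1,3-trioxygenated butadiene. The feature exploited is that the depside oxygen on C4' of ring B is formally the enol oxygen of a β-keto ester, so the ring-A acyl group can be attached before ring B exists and no ring-B phenol has to be differentiated. One thermal (4+2) cycloaddition, followed by loss of methanol and silicon, delivers complete ring B with its C2' phenol. The precursor is the silyl ketene acetal diene of the enol ester made from methyl 2-methyl-3-oxobutanoate and the tribenzyl, dioxolane-protected ring-A acid.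

Key step: step 10

Remark on numbering: ring A is the acyl ring (C1 carboxyl-bearing, C2 OH, C3 CHO, C4 OH, C5 OH, C6 CH3); ring B carries primed locants (C1' CO2CH3, C2' OH, C3' CH3, C4' O-acyl, C5' H, C6' CH3).

Remark on geometry: enol ester 15, dienolate 16 and diene 17 may form as mixtures of double-bond isomers; one isomer is drawn because the geometry is lost in steps 9 and 10. Compounds 12 and 19 are racemic, and their stereocentres do not survive.

Step 1
Reactants: 1 2,4-dihydroxy-6-methylbenzaldehyde
Product: 2 2,4-bis(benzyloxy)-6-methylbenzaldehyde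
Conditions: BnBr (2.4 equiv), K2CO3, DMF, 60 °C
Reagents that add atoms: benzyl bromide, BrCc1ccccc1
Why: Williamson ether synthesis, in which both phenoxides, including the hydrogen-bonded ortho one, should be alkylated by the reactive benzylic bromide in warm DMF.

Step 2
Reactants: 2 2,4-bis(benzyloxy)-6-methylbenzaldehyde
Product: 4 2,4-bis(benzyloxy)-6-methylphenol, via aryl formate 3 (not isolated)
Conditions: mCPBA, CH2Cl2, 0 °C to rt; then K2CO3 (cat.), MeOH, rt
Reagents that add atoms: 3-chloroperbenzoic acid, OOC(=O)c1cccc(Cl)c1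
Why: Baeyer–Villiger (Dakin-type) oxidation, in which the electron-rich ortho,para-dialkoxyaryl group migrates in preference to hydrogen and the resulting formate is removed by methanolysis.

Step 3
Reactants: 4 2,4-bis(benzyloxy)-6-methylphenol
Product: 5 1,2,5-tris(benzyloxy)-3-methylbenzene
Conditions: BnBr, K2CO3, DMF, 60 °C
Reagents that add atoms: benzyl bromide, BrCc1ccccc1
Why: Williamson ether synthesis on the flanked phenoxide, which should remain nucleophilic enough towards a benzylic bromide in a dipolar solvent.

Step 4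
Reactants: 5 1,2,5-tris(benzyloxy)-3-methylbenzene
Product: 7 2,3,6-tris(benzyloxy)-4-methylbenzaldehyde, via aryllithium 6 (not isolated)
Conditions: n-BuLi, THF, 0 °C; then DMF, 0 °C to rt; 1 M HCl work-up
Reagents that add atoms: N,N-dimethylformamide, CN(C)C=O
Why: Directed ortho-metalation followed by Bouveault formylation, the ring C–H flanked by two benzyloxy groups (future C3 of ring A) being the most acidic and doubly coordinated site, as in the lithiation of 1,3-bis- and 1,3,5-tris(benzyloxy)benzenes.

Step 5
Reactants: 7 2,3,6-tris(benzyloxy)-4-methylbenzaldehyde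
Product: 8 2,3,6-tris(benzyloxy)-5-bromo-4-methylbenzaldehyde
Conditions: NBS, MeCN, 0 °C to rt, dark
Reagents that add atoms: N-bromosuccinimide, O=C1CCC(=O)N1Br
Why: Electrophilic aromatic bromination at the only ring position left (future C1 of ring A), which is ortho and para to benzyloxy groups and meta to the formyl group, with polar ionic conditions chosen to avoid benzylic radical bromination.

Step 6
Reactants: 8 2,3,6-tris(benzyloxy)-5-bromo-4-methylbenzaldehyde
Product: 9 2-[2,3,6-tris(benzyloxy)-5-bromo-4-methylphenyl]-1,3-dioxolane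
Conditions: HOCH2CH2OH, TsOH (cat.), toluene, reflux, Dean–Stark
Reagents that add atoms: ethane-1,2-diol, OCCO
Why: Acid-catalysed acetalisation driven by azeotropic removal of water, which aryl benzyl ethers and the aryl bromide tolerate.

Step 7
Reactants: 9 2-[2,3,6-tris(benzyloxy)-5-bromo-4-methylphenyl]-1,3-dioxolane
Product: 11 2,4,5-tris(benzyloxy)-3-(1,3-dioxolan-2-yl)-6-methylbenzoic acid, via aryllithium 10 (not isolated)
Conditions: n-BuLi, THF, −78 °C; then CO2, −78 °C to rt; cold 10% aq. citric acid work-up
Reagents that add atoms: carbon dioxide, O=C=O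
Why: Bromine–lithium exchange, which outruns any deprotonation at −78 °C, followed by carboxylation of the aryllithium, the dioxolane being inert to the base and to a weakly acidic work-up.

Step 8
Reactants: 11 2,4,5-tris(benzyloxy)-3-(1,3-dioxolan-2-yl)-6-methylbenzoic acid; 12 methyl 2-methyl-3-oxobutanoate
Product: 15 methyl (2E)-3-{[2,4,5-tris(benzyloxy)-3-(1,3-dioxolan-2-yl)-6-methylbenzoyl]oxy}-2-methylbut-2-enoate, via acid chloride 13 (not isolated), via sodium enolate 14 (not isolated)
Conditions: 11, Me2C=C(Cl)NMe2, CH2Cl2, 0 °C to rt; separately 12, NaH, THF, 0 °C; combine, DMPU, 0 °C to rt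
Reagents that add atoms: none
Why: O-acylation of a β-keto ester enolate, in which the neutral chloroenamine gives the acid chloride without HCl (sparing the dioxolane) and the α-methylated enolate in a dipolar medium should attack the hindered, hard aroyl chloride through oxygen because C-acylation would create a congested quaternary centre.

Step 9
Reactants: 15 methyl (2E)-3-{[2,4,5-tris(benzyloxy)-3-(1,3-dioxolan-2-yl)-6-methylbenzoyl]oxy}-2-methylbut-2-enoate
Product: 17 4-methoxy-3-methyl-4-(trimethylsilyloxy)buta-1,3-dien-2-yl 2,4,5-tris(benzyloxy)-3-(1,3-dioxolan-2-yl)-6-methylbenzoate, via lithium dienolate 16 (not isolated)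
Conditions: Me3SiCl (3 equiv), THF, −78 °C; LiN(iPr)2 (1.2 equiv) added slowly; concentrate, hexane, filter under argon, use crude
Reagents that add atoms: chlorotrimethylsilane, C[Si](C)(C)Cl
Why: Vinylogous (γ) deprotonation of a β-oxygenated enoate and O-silylation of the extended enolate, the standard entry to 1-alkoxy-1-silyloxybuta-1,3-dienes, run with the silyl chloride already present so that the dienolate is trapped at once while the di-ortho-substituted aroyl group resists attack and acyl transfer.

Step 10
Reactants: 17 4-methoxy-3-methyl-4-(trimethylsilyloxy)buta-1,3-dien-2-yl 2,4,5-tris(benzyloxy)-3-(1,3-dioxolan-2-yl)-6-methylbenzoate; 18 methyl but-2-ynoate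
Product: 21 methyl 4-{[2,4,5-tris(benzyloxy)-3-(1,3-dioxolan-2-yl)-6-methylbenzoyl]oxy}-2-hydroxy-3,6-dimethylbenzoate, via cycloadduct 19 (not isolated), via dienone 20 (not isolated)
Conditions: 18 (5 equiv), toluene, sealed tube, 120–130 °C; then Bu4NF, AcOH, THF, 0 °C
Reagents that add atoms: none
Why: The diene is a vinylogous silyl ketene acetal whose HOMO is largest at the CH2 terminus (C5'), and it should combine with the ynoate, whose LUMO is largest at the methyl-bearing β-carbon (C6'), in a concerted but asynchronous normal-demand Diels–Alder reaction that forms C5'–C6' ahead of C1'–C2'. The closest known reaction type is the cycloaddition–aromatisation of 1-alkoxy-1-silyloxybuta-1,3-dienes with alkynoates to give salicylates, applied here to a diene whose C4' oxygen carries an aroyl instead of a silyl group. Ring B is closed as a six-membered carbocycle by intermolecular (4+2) cycloaddition, giving cyclohexa-1,4-diene 19. Buffered fluoride then removes silicon from the mixed ketal at C2', the hemiketal loses methanol to give dienone 20, and a proton shift from C5' to oxygen aromatises ring B to the C2' phenol, which is hydrogen-bonded to the C1' ester. The only stereocentre formed (C2' of 19) is erased in this sequence, so no stereocontrol is needed. The one selectivity needed is regiochemistry, and it is secured by matched polarity (two donor oxygens on C2' make C5' nucleophilic, the ester makes C6' electrophilic), while the benzyl ethers, dioxolane and hindered aryl ester should be inert to heat and buffered fluoride.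

Step 11
Reactants: 21 methyl 4-{[2,4,5-tris(benzyloxy)-3-(1,3-dioxolan-2-yl)-6-methylbenzoyl]oxy}-2-hydroxy-3,6-dimethylbenzoate
Product: 22 methyl 4-{[2,4,5-tris(benzyloxy)-3-formyl-6-methylbenzoyl]oxy}-2-hydroxy-3,6-dimethylbenzoate
Conditions: 1 M HCl, THF, rt
Reagents that add atoms: water, O
Why: Acid-catalysed acetal hydrolysis through an aryl-stabilised oxocarbenium ion, under conditions that should leave the benzyl ethers, the hindered depside ester and the methyl ester untouched.

Step 12
Reactants: 22 methyl 4-{[2,4,5-tris(benzyloxy)-3-formyl-6-methylbenzoyl]oxy}-2-hydroxy-3,6-dimethylbenzoate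
Product: 23 methyl 4-[(3-formyl-2,4,5-trihydroxy-6-methylbenzoyl)oxy]-2-hydroxy-3,6-dimethylbenzoate (CNP0216802.0)
Conditions: H2 (1 atm), Pd/C, EtOAc, rt; filtration and work-up under argon
Reagents that add atoms: none
Why: Catalytic hydrogenolysis of three aryl benzyl ethers in a neutral, non-protic solvent, where O-benzyl cleavage should be much faster than reduction of the flanked formyl group, which becomes hydrogen-bonded to the freed C2 and C4 hydroxyls.

Compound list
1 | 2,4-dihydroxy-6-methylbenzaldehyde | Cc1cc(O)cc(O)c1C=O | starting material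
2 | 2,4-bis(benzyloxy)-6-methylbenzaldehyde | Cc1cc(OCc2ccccc2)cc(OCc2ccccc2)c1C=O | intermediate
3 | 2,4-bis(benzyloxy)-6-methylphenyl formate | Cc1cc(OCc2ccccc2)cc(OCc2ccccc2)c1OC=O | intermediate (not isolated)
4 | 2,4-bis(benzyloxy)-6-methylphenol | Cc1cc(OCc2ccccc2)cc(OCc2ccccc2)c1O | intermediate
5 | 1,2,5-tris(benzyloxy)-3-methylbenzene | Cc1cc(OCc2ccccc2)cc(OCc2ccccc2)c1OCc1ccccc1 | intermediate
6 | [2,3,6-tris(benzyloxy)-4-methylphenyl]lithium | [Li]c1c(OCc2ccccc2)cc(C)c(OCc2ccccc2)c1OCc1ccccc1 | intermediate (not isolated)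
7 | 2,3,6-tris(benzyloxy)-4-methylbenzaldehyde | O=Cc1c(OCc2ccccc2)cc(C)c(OCc2ccccc2)c1OCc1ccccc1 | intermediate
8 | 2,3,6-tris(benzyloxy)-5-bromo-4-methylbenzaldehyde | O=Cc1c(OCc2ccccc2)c(Br)c(C)c(OCc2ccccc2)c1OCc1ccccc1 | intermediate
9 | 2-[2,3,6-tris(benzyloxy)-5-bromo-4-methylphenyl]-1,3-dioxolane | Cc1c(Br)c(OCc2ccccc2)c(C2OCCO2)c(OCc2ccccc2)c1OCc1ccccc1 | intermediate
10 | [2,4,5-tris(benzyloxy)-3-(1,3-dioxolan-2-yl)-6-methylphenyl]lithium | [Li]c1c(C)c(OCc2ccccc2)c(OCc2ccccc2)c(C2OCCO2)c1OCc1ccccc1 | intermediate (not isolated)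
11 | 2,4,5-tris(benzyloxy)-3-(1,3-dioxolan-2-yl)-6-methylbenzoic acid | OC(=O)c1c(C)c(OCc2ccccc2)c(OCc2ccccc2)c(C2OCCO2)c1OCc1ccccc1 | intermediate
12 | methyl 2-methyl-3-oxobutanoate (racemic) | CC(=O)C(C)C(=O)OC | starting material
13 | 2,4,5-tris(benzyloxy)-3-(1,3-dioxolan-2-yl)-6-methylbenzoyl chloride | ClC(=O)c1c(C)c(OCc2ccccc2)c(OCc2ccccc2)c(C2OCCO2)c1OCc1ccccc1 | intermediate (not isolated)
14 | sodium (Z)-enolate of methyl 2-methyl-3-oxobutanoate | [Na+].C/C([O-])=C(C)/C(=O)OC | intermediate (not isolated)
15 | methyl (2E)-3-{[2,4,5-tris(benzyloxy)-3-(1,3-dioxolan-2-yl)-6-methylbenzoyl]oxy}-2-methylbut-2-enoate | C/C(OC(=O)c1c(C)c(OCc2ccccc2)c(OCc2ccccc2)c(C2OCCO2)c1OCc1ccccc1)=C(C)\C(=O)OC | intermediate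
16 | lithium dienolate of 15 (lithium 3-aroyloxy-1-methoxy-2-methylbuta-1,3-dien-1-olate) | [Li+].C=C(OC(=O)c1c(C)c(OCc2ccccc2)c(OCc2ccccc2)c(C2OCCO2)c1OCc1ccccc1)/C(C)=C(/OC)[O-] | intermediate (not isolated)
17 | 4-methoxy-3-methyl-4-(trimethylsilyloxy)buta-1,3-dien-2-yl 2,4,5-tris(benzyloxy)-3-(1,3-dioxolan-2-yl)-6-methylbenzoate | C=C(OC(=O)c1c(C)c(OCc2ccccc2)c(OCc2ccccc2)c(C2OCCO2)c1OCc1ccccc1)/C(C)=C(/OC)O[Si](C)(C)C | intermediate
18 | methyl but-2-ynoate | CC#CC(=O)OC | starting material
19 | methyl 4-{[2,4,5-tris(benzyloxy)-3-(1,3-dioxolan-2-yl)-6-methylbenzoyl]oxy}-6-methoxy-2,5-dimethyl-6-(trimethylsilyloxy)cyclohexa-1,4-diene-1-carboxylate (racemic) | COC(=O)C1=C(C)CC(OC(=O)c2c(C)c(OCc3ccccc3)c(OCc3ccccc3)c(C3OCCO3)c2OCc2ccccc2)=C(C)C1(OC)O[Si](C)(C)C | intermediate (not isolated)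
20 | methyl 4-{[2,4,5-tris(benzyloxy)-3-(1,3-dioxolan-2-yl)-6-methylbenzoyl]oxy}-2,5-dimethyl-6-oxocyclohexa-1,4-diene-1-carboxylate | COC(=O)C1=C(C)CC(OC(=O)c2c(C)c(OCc3ccccc3)c(OCc3ccccc3)c(C3OCCO3)c2OCc2ccccc2)=C(C)C1=O | intermediate (not isolated)
21 | methyl 4-{[2,4,5-tris(benzyloxy)-3-(1,3-dioxolan-2-yl)-6-methylbenzoyl]oxy}-2-hydroxy-3,6-dimethylbenzoate | COC(=O)c1c(C)cc(OC(=O)c2c(C)c(OCc3ccccc3)c(OCc3ccccc3)c(C3OCCO3)c2OCc2ccccc2)c(C)c1O | intermediate
22 | methyl 4-{[2,4,5-tris(benzyloxy)-3-formyl-6-methylbenzoyl]oxy}-2-hydroxy-3,6-dimethylbenzoate | COC(=O)c1c(C)cc(OC(=O)c2c(C)c(OCc3ccccc3)c(OCc3ccccc3)c(C=O)c2OCc2ccccc2)c(C)c1O | intermediate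
23 | methyl 4-[(3-formyl-2,4,5-trihydroxy-6-methylbenzoyl)oxy]-2-hydroxy-3,6-dimethylbenzoate | COC(=O)c1c(C)cc(OC(=O)c2c(C)c(O)c(O)c(C=O)c2O)c(C)c1O | target

Total step count: 12.
Longest linear sequence: 12 steps (1 to 23); 12 and 18 enter as purchased materials in steps 8 and 10.

Steps most likely to fail

Step 10. The cycloaddition may be slower than thermal breakdown of the diene (loss of silicon, acyl migration), because an acyloxy group on C4' donates less than a silyloxy group and a 3-substituted ynoate is a sluggish dienophile. The fallback is a classical depside esterification that does not build ring B at all. It sets out from acid 11, which is converted into chloride 13 as in step 8 and used to acylate commercial methyl 2,4-dihydroxy-3,6-dimethylbenzoate F1 (Et3N, DMAP cat., CH2Cl2, 0 °C to rt). Acylation should occur at the 4-hydroxyl, the 2-hydroxyl being held in a hydrogen bond to the ester. This gives 21 directly, and the route resumes at step 11.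

Step 9. Deprotonation may go astray: lateral metalation of the C6 methyl of ring A (ortho to the ester carbonyl) or attack of the amide base on the enol ester may compete with removal of the γ-proton. The fallback reaches the same diene from an isomer that needs only ordinary α-deprotonation. It sets out from acid 11, which adds across the terminal alkyne methyl 2-methylbut-3-ynoate F2 in a ruthenium-catalysed Markovnikov hydro-acyloxylation ([RuCl2(p-cymene)]2, P(2-furyl)3, Na2CO3 cat., toluene, 50 °C). This gives the deconjugated enol ester methyl 3-{[2,4,5-tris(benzyloxy)-3-(1,3-dioxolan-2-yl)-6-methylbenzoyl]oxy}-2-methylbut-3-enoate F3. Its ester α-proton, which is also allylic, should be removed by LiN(SiMe3)2 at −78 °C in the presence of Me3SiCl, and O-silylation brings the route back at diene 17.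

Step 12. The formyl group on C3 may be over-reduced on the catalyst, or the hydroquinone-type ring A (para C2/C5 hydroxyls) may be oxidised by air during filtration. The fallback is a non-reductive Lewis-acid debenzylation. It sets out from 22, which is treated with BCl3 and pentamethylbenzene as benzyl-cation scavenger (CH2Cl2, −78 °C, then aqueous quench under argon), and comes back at target 23. No new compound is made on the way (F0).

Further compounds
F1 | step 10 | methyl 2,4-dihydroxy-3,6-dimethylbenzoate | COC(=O)c1c(C)cc(O)c(C)c1O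
F2 | step 9 | methyl 2-methylbut-3-ynoate (racemic) | C#CC(C)C(=O)OC
F3 | step 9 | methyl 3-{[2,4,5-tris(benzyloxy)-3-(1,3-dioxolan-2-yl)-6-methylbenzoyl]oxy}-2-methylbut-3-enoate (racemic) | C=C(OC(=O)c1c(C)c(OCc2ccccc2)c(OCc2ccccc2)c(C2OCCO2)c1OCc1ccccc1)C(C)C(=O)OC
F0 | step 12 | none | none
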